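## Structural features

The target is a sesquiterpenoid arene. A cis-fused decalin (ring A: C1–C5 and C10; ring B: C5–C10, drimane numbering) is joined through an exocyclic trisubstituted alkene C9=C11 to C3 of a 2,4,5-trihydroxybenzaldehyde ring. Ring A carries the gem-dimethyl group at C4; the ring fusion has the C5 hydrogen and the methyl group of quaternary C10 on the same face (5R,10S); C8 (S) bears a methyl group cis to the C10 methyl, so C8, C9 and C10 form a methyl–sp2–methyl triad. The alkene is E, with the aryl ring on the C8 side, away from quaternary C10. Fragile elements are the hydroxyquinol-type arene (air oxidation, worst under base), the aldehyde, and the electron-rich styrene, whose protonation would let the ortho hydroxyl close a spiro dihydrobenzofuran at C9; C8 cannot be corrected once C9 is olefinic. The real difficulty is steric: quaternary C10 stands next to C5, which carries the neopentyl C4, and C9 is flanked by C10 and C8, so bond formation at C9 and C10 and control of the alkene geometry are the hard points. The key step exploits the fact that ring B, with C6 and C9 para to each other and methyl groups on C8 and C10, has the carbon pattern of 2,6-dimethylbenzoquinone, and that C1–C4 with both methyls on C4 is a 1,1-dimethylbutadiene: cycloaddition across C5=C10 forms ring A and fixes the cis fusion in one operation.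

## Logic of the disconnections

**20 ⇒ 18.** The three aryl O–H bonds are traced back to O–CH2OCH3 acetal bonds. The free hydroxyquinol aldehyde cannot pass through organolithium chemistry or a dehydration, and acetals also serve as directing groups earlier. The gain is a robust, non-acidic aromatic half. The demand is an unmasking in the last step that avoids protic acid, because the styrene of 20 could cyclise onto C9.

**18 ⇒ 17.** The C9=C11 π bond is cut by adding water back, hydroxyl on C11 and hydrogen on C9. With the hydroxyl on C11, H9 is the only β-hydrogen, so the elimination cannot reach C8 or give a ring alkene. The geometry problem becomes one of thermodynamic preference. The demand is that both C11 epimers of 17 converge on the E alkene.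

**17 ⇒ 12 + 14.** The C11–C3(aryl) σ bond is cut, with C11 as a carbonyl carbon and the aryl carbon as a carbanion. That aryl carbon lies between two acetal oxygens, the natural site for directed lithiation. The molecule divides into a C15 terpenoid half and a C7 aromatic half. The demand is regioselective lithiation of 14 with its formyl group masked in the flask, and addition to the hindered, enolisable carbonyl of 12.

**14 ⇒ 13.** Three O–CH2 bonds are cut. This is a pure protection step and leads to a purchasable compound. The demand is complete alkylation, including the hydroxyl hydrogen-bonded to the formyl group.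

**12 ⇒ 11 ⇒ 9 ⇒ 8.** The C9–C11 bond is cut after stepping C11 back through its oxidation levels to a C9=C11 methylene and then to the C9 carbonyl of 8. A carbonyl between C8 and C10 should accept only the smallest carbon nucleophile, so a direct benzylidenation of 8 is judged unrealistic; C11 is brought in as CH2 and functionalised afterwards. The gain is that 8 has a single functional group and an adjustable C8 centre. The demand is olefination of a very hindered ketone and anti-Markovnikov hydration of the resulting alkene.

**8 ⇒ 5 ⇒ 4.** The two C6–H bonds are traced back to C6=N and then C6=O, and the C8 configuration is left open. The C6 carbonyl is what the quinone leaves behind, and its removal through a hydrazone avoids strong base while C5 is still enolisable. The gain is that 4 is a 1,4-diketone one reduction away from a quinone adduct. The demand is discrimination of C6 from C9, no epimerisation at C5, and an equilibrium at C8 that favours the methyl cis to the C10 methyl.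

**4 ⇒ 3.** C–H bonds at C2, C3, C7 and C8 are cut by reintroducing the two alkenes. This reveals the ene-dione and the ring A alkene of a cycloadduct. The demand is hydrogenation without ketone reduction.

**3 ⇒ 1 + 2.** The C1–C10 and C4–C5 bonds are cut, opening ring A. Both fragments are purchasable, every ring carbon and all four methyl groups of the decalin are present, and C5 and C10 arise together. The demand is a catalyst-controlled choice of enantiotopic alkene face, with the CH2 end of 2 bonding to the methyl-bearing carbon, from a diene that reaches the reactive conformation reluctantly.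

## Other disconnections considered

**Alternative 1:** The cut runs through C5–C10 and C8–C9 and opens both rings, leading to the acyclic triene imide A1, (S)-4-benzyl-3-[(2E,8Z,10E)-3,7,7-trimethyldodeca-2,8,10-trienoyl]oxazolidin-2-one. Forward, Me2AlCl would chelate the imide and the (5Z,7E)-diene would add intramolecularly to the trisubstituted enoyl alkene, giving the cis-fused octalin A2 with the acyl oxazolidinone on C9.
- In its favour: rings A and B and four stereocentres come from one step. The Z geometry at C5=C6 forces the tether exo, so cis fusion is enforced. C8 is set kinetically by the E geometry at C7=C8. Quaternary C4 offers no hydrogen for a 1,5-shift of the Z-diene. C11 arrives as the acyl carbon.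
- Against it: the β,β-disubstituted enoyl imide is a weak dienophile that must still create quaternary C10. A1 needs a long linear synthesis (a Z-alkene next to a quaternary carbon, an E-trisubstituted enoate). The chirality source is stoichiometric.
- Comparison: on structure A2 is better than 3, since it has no superfluous C6 oxygen, needs no C9 homologation, and does not rely on equilibration at C8. On mechanism the two are equal: both are suprafacial [4+2] reactions with the same cis-fusion logic, and both carry the handicap of a cis-substituted diene. On step economy the chosen plan is better: it starts its key step from two purchased compounds with a catalytic chirality source, whereas the route through A1 and A2 would need roughly half as many steps again.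

**Alternative 2:** The cut is C1–C10, paired in the forward sense with cleavage of a carbinol–bridgehead bond in the bicyclic carbinol A3, 1,3,3,5-tetramethyl-2-vinylbicyclo[2.2.2]oct-5-en-2-ol (vinyl syn to the alkene bridge). Forward, KH and 18-crown-6 would trigger the anionic oxy-Cope rearrangement to the cis-fused octalone A4 (C3 ketone, C8=C9 alkene).
- In its favour: the rearrangement is intramolecular and should be far less sensitive to the steric problem at C10 than a bimolecular cycloaddition; on reliability of the ring A-forming event it is the better step. The rigid bicycle fixes the cis fusion, which makes it equal to the chosen plan on relative configuration. All four methyl groups are in place.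
- Against it: A4 has its oxygen at C3, where the target has none, and no oxygen at C9, where C11 must be attached. The C3 ketone must be removed and the C8=C9 alkene hydroborated and oxidised, which also has to set C8, before the same C9 end-game begins. A3 is chiral, and its usual origin (dearomatised phenol, cycloaddition, vinyl addition to a ketone between a quaternary carbon and a bridgehead) gives a racemate unless a resolution or a further asymmetric step is added.
- Comparison: equal on cis fusion, better on the robustness of the key bond formation, worse on absolute stereocontrol, on placement of functionality and on step count.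

**Alternative 3:** The cut is C9–C10, opening ring B and leading to the aryl enyne A5, 3-[(3S)-3-methyl-5-[(1R)-2,6,6-trimethylcyclohex-2-en-1-yl]pent-1-yn-1-yl]-2,4,5-tris(methoxymethoxy)benzaldehyde. Forward, a palladium hydride from Pd(OAc)2, a triarylphosphine and AcOH would add across the alkyne with palladium on C9; the vinylpalladium would insert the C10=C1 ring alkene and β-hydride elimination would give A6, the 1,2-dehydro analogue of 18.
- In its favour: the E geometry follows from syn hydropalladation and is set by mechanism, not by thermodynamic preference, which is better than the chosen plan on this point. The aryl unit is already attached. No hindered ketone and no extraneous oxygen appear. C5 comes from the ring stereocentre of A5, and the cis fusion is enforced by the tether, which is equal to the chosen plan.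
- Against it: palladium must end on C9 and not on C11 of an aryl–alkyl alkyne with a di-ortho-substituted aryl group. Insertion into a trisubstituted ring alkene to create quaternary C10 in a six-membered closure is slow against alkyne oligomerisation or reduction. The propargylic C8 centre of A5 needs its own asymmetric step, 1,4 to C5. The extra C1=C2 alkene of A6 must then be hydrogenated in the presence of the styrene and the aldehyde.
- Comparison: the plan is more convergent on paper and superior on alkene geometry, but carries a higher risk at the key step, and the step count is comparable at best once A5 is made.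

Key step: step 1

Remarks on the chemistry:
- Drimane numbering is used for the decalin throughout (C11 is the benzylic carbon); names in the compound list use naphthalene numbering.
- The structures are mutually consistent: 20 is cis-fused, and C5 and C10 of 3 already have the configuration of 20 (5R,10S).
- (R)-BINOL is assumed to deliver the (5R,10S) sense in step 1; should the sense be opposite, (S)-BINOL is used and nothing else changes.
- Compounds 4 to 7 are carried as C8 epimer mixtures and 17 as a C11 epimer mixture; they are settled in steps 4 and 10.

## Route

Step 1
Reactants: 1 2,6-dimethyl-1,4-benzoquinone; 2 4-methylpenta-1,3-diene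
Product: 3 (4aR,8aS)-2,5,5,8a-tetramethyl-4a,5,8,8a-tetrahydronaphthalene-1,4-dione
Conditions: (R)-BINOL (20 mol %), TiCl2(O-i-Pr)2 (20 mol %), 4 Å MS, CH2Cl2, −30 °C → rt; 2 (4 equiv, freed of 2-methylpenta-1,3-diene)
Reagents that add atoms: none
Why: Lewis-acid-catalysed normal-demand Diels–Alder reaction with a BINOL–titanium dichloride catalyst, the closest known class being chiral-Lewis-acid-catalysed cycloadditions of methyl-substituted benzoquinones with simple dienes. The tetravalent titanium centre should bind the unhindered, more basic C6 carbonyl (flanked by two CH groups and fed by both β-methyl groups) and not the C9 carbonyl buried between the two methyl-bearing carbons, which makes C10 the electrophilic β-carbon. Ring A is closed by a concerted but asynchronous suprafacial–suprafacial [4+2] cycloaddition in which the C1–C10 bond leads and the C4–C5 bond follows. The CH2 terminus of 2 has the larger HOMO coefficient and is also the smaller end, so electronic and steric preferences agree in joining CH2 to methyl-bearing C10 and CMe2 to C5, which avoids vicinal quaternary carbons. C5 and C10 are created together: their cis relationship follows from suprafacial addition across one quinone alkene, and their absolute configuration from the BINOL ligand, which must choose one of the two enantiotopic alkene faces. Neither diene terminus is stereogenic, so endo or exo approach is of no consequence. Excess diene, freed of its more reactive 2-methyl isomer, and a slow warm-up are meant to offset the reluctance of 2 to reach the s-cis conformation; the angular methyl at C10 blocks aromatisation of 3.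

Step 2
Reactants: 3 (4aR,8aS)-2,5,5,8a-tetramethyl-4a,5,8,8a-tetrahydronaphthalene-1,4-dione
Product: 4 (4aR,8aS)-2,5,5,8a-tetramethyloctahydronaphthalene-1,4-dione (C8 epimers)
Conditions: H2 (3 atm), 10% Pd/C, EtOAc, rt
Reagents that add atoms: none
Why: Heterogeneous catalytic hydrogenation; the electron-poor C7=C8 alkene of the ene-dione and the cis-disubstituted C2=C3 alkene are both saturated under neutral conditions that should leave the C5 hydrogen next to the C6 ketone untouched, and C8 is formed as an epimer mixture that is settled in step 4.

Step 3
Reactants: 4 (4aR,8aS)-2,5,5,8a-tetramethyloctahydronaphthalene-1,4-dione (C8 epimers)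
Product: 5 C6 mono(p-toluenesulfonylhydrazone) of 4
Conditions: TsNHNH2 (1.05 equiv), EtOH, 50 °C
Reagents that add atoms: p-toluenesulfonyl hydrazide, Cc1ccc(cc1)S(=O)(=O)NN
Why: Hydrazone condensation; the C6 carbonyl has a CH2 neighbour whereas C9 lies between quaternary C10 and methyl-bearing C8 and should not condense, and a planar C=N needs less room next to C4 than a dithioketal would.

Step 4
Reactants: 5 C6 mono(p-toluenesulfonylhydrazone) of 4
Product: 8 (2S,4aR,8aS)-2,5,5,8a-tetramethyloctahydronaphthalen-1(2H)-one, via boryl hydrazine 6 (not isolated), via ketone epimer mixture 7 (not isolated)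
Conditions: catecholborane, CHCl3, 0 °C → rt; NaOAc·3H2O, reflux; then NaOMe, MeOH, rt
Reagents that add atoms: none
Why: Caglioti-type reduction of a tosylhydrazone with catecholborane: hydride transfer to C=N, acetate-induced loss of sulfinate and loss of N2 from the diazene give the C6 methylene without strong base while C5 is still enolisable. Methoxide then equilibrates C8 through the C9 enolate, the only enolisable site left; the epimer with the C8 methyl equatorial and cis to the C10 methyl should prevail, because the chair–chair form that keeps C4 equatorial on ring B has the C10 methyl equatorial there, so the other epimer would have to place its methyl syn-axial to C1.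

Step 5
Reactants: 8 (2S,4aR,8aS)-2,5,5,8a-tetramethyloctahydronaphthalen-1(2H)-one
Product: 9 (2S,4aR,8aS)-2,5,5,8a-tetramethyl-1-methylidenedecahydronaphthalene
Conditions: Ph3PCH3Br, KOt-Bu, toluene, 90 °C
Reagents that add atoms: methyltriphenylphosphonium bromide, C[P+](c1ccccc1)(c1ccccc1)c1ccccc1.[Br-]
Why: Wittig methylenation under the potassium tert-butoxide conditions used for hindered ketones; the small unstabilised ylide can reach C9 between C8 and C10, and the basic medium only holds C8 at its equilibrium configuration.

Step 6
Reactants: 9 (2S,4aR,8aS)-2,5,5,8a-tetramethyl-1-methylidenedecahydronaphthalene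
Product: 11 [(1R,2S,4aR,8aS)-2,5,5,8a-tetramethyldecahydronaphthalen-1-yl]methanol, via alkylborane 10 (not isolated)
Conditions: BH3·THF, THF, 0 °C → rt; then NaOH, H2O2, 0 °C → rt
Reagents that add atoms: hydrogen peroxide, OO
Why: Hydroboration–oxidation; boron adds to the unhindered terminal carbon C11 and hydrogen should be delivered to C9 on the face away from axial C1, which makes the C9 hydrogen cis to both methyl groups, a centre that is removed again in step 10.

Step 7
Reactants: 11 [(1R,2S,4aR,8aS)-2,5,5,8a-tetramethyldecahydronaphthalen-1-yl]methanol
Product: 12 (1R,2S,4aR,8aS)-2,5,5,8a-tetramethyldecahydronaphthalene-1-carbaldehyde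
Conditions: DMP, CH2Cl2, 0 °C → rt
Reagents that add atoms: none
Why: Dess–Martin oxidation of a primary alcohol to the aldehyde under near-neutral conditions; epimerisation at C9 would be of no consequence.

Step 8
Reactants: 13 2,4,5-trihydroxybenzaldehyde
Product: 14 2,4,5-tris(methoxymethoxy)benzaldehyde
Conditions: MOMCl (3.6 equiv), i-Pr2NEt, CH2Cl2, 0 °C → rt, under N2
Reagents that add atoms: chloromethyl methyl ether, COCCl
Why: Williamson-type O-alkylation of the three phenols to mixed acetals; methoxymethyl ethers survive organolithium reagents, direct ortho-lithiation and can be removed at the end without protic acid.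

Step 9
Reactants: 14 2,4,5-tris(methoxymethoxy)benzaldehyde; 12 (1R,2S,4aR,8aS)-2,5,5,8a-tetramethyldecahydronaphthalene-1-carbaldehyde
Product: 17 3-{hydroxy[(1R,2S,4aR,8aS)-2,5,5,8a-tetramethyldecahydronaphthalen-1-yl]methyl}-2,4,5-tris(methoxymethoxy)benzaldehyde (C11 epimers), via amino alkoxide 15 (not isolated), via aryllithium 16 (not isolated)
Conditions: LiN(CH2CH2)2NMe (from N-methylpiperazine, n-BuLi), THF, −20 °C; n-BuLi, −20 °C; 12, −78 → −30 °C; H2O
Reagents that add atoms: none
Why: In situ protection of the formyl group as an α-amino alkoxide, directed ortho-metalation and 1,2-addition of the aryllithium: the C3 hydrogen lies between two methoxymethoxy groups and is the most acidic ring position, while the weakly directing piperazine adduct keeps C6 unattractive. The aryllithium adds to the neopentyl-type aldehyde at low temperature and aqueous work-up returns the formyl group; C11 forms as an epimer mixture that converges in step 10.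

Step 10
Reactants: 17 3-{hydroxy[(1R,2S,4aR,8aS)-2,5,5,8a-tetramethyldecahydronaphthalen-1-yl]methyl}-2,4,5-tris(methoxymethoxy)benzaldehyde (C11 epimers)
Product: 18 3-{(E)-[(2S,4aR,8aS)-2,5,5,8a-tetramethyloctahydronaphthalen-1(2H)-ylidene]methyl}-2,4,5-tris(methoxymethoxy)benzaldehyde
Conditions: Burgess reagent (Et3N+SO2N−CO2Me), PhMe, 60 °C
Reagents that add atoms: none
Why: Burgess dehydration; C11 has only one β-hydrogen (H9), so the alkene can form only between C9 and C11 and C8 is untouched, and the strongly stabilised benzylic ion pair should collapse through the conformer that keeps the aryl group away from quaternary C10, giving the E isomer from either C11 epimer.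

Step 11
Reactants: 18 3-{(E)-[(2S,4aR,8aS)-2,5,5,8a-tetramethyloctahydronaphthalen-1(2H)-ylidene]methyl}-2,4,5-tris(methoxymethoxy)benzaldehyde
Product: 20 2,4,5-trihydroxy-3-{(E)-[(2S,4aR,8aS)-2,5,5,8a-tetramethyloctahydronaphthalen-1(2H)-ylidene]methyl}benzaldehyde, via tris(trimethylsilyl) ether 19 (not isolated)
Conditions: TMSOTf, 2,2'-bipyridyl, CH2Cl2, 0 °C → rt; then H2O
Reagents that add atoms: none
Why: Silyl triflate–bipyridyl cleavage of aromatic methoxymethyl ethers (acetal exchange): each acetal is converted into an aryl silyl ether and a pyridinium salt, and water then frees the phenols, so no protic acid meets the electron-rich styrene, which could otherwise be protonated and trapped at C9 by the ortho hydroxyl.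

## Compound list

1 | 2,6-dimethyl-1,4-benzoquinone | CC1=CC(=O)C=C(C)C1=O | starting material
2 | 4-methylpenta-1,3-diene | C=CC=C(C)C | starting material
3 | (4aR,8aS)-2,5,5,8a-tetramethyl-4a,5,8,8a-tetrahydronaphthalene-1,4-dione (cis-fused; C2=C3 and C7=C8 alkenes, C6 and C9 ketones in drimane numbering) | CC1=CC(=O)[C@@H]2C(C)(C)C=CC[C@]2(C)C1=O | intermediate
4 | (4aR,8aS)-2,5,5,8a-tetramethyloctahydronaphthalene-1,4-dione, epimer mixture at drimane C8 | CC1CC(=O)[C@@H]2C(C)(C)CCC[C@]2(C)C1=O | intermediate
5 | C6 mono(p-toluenesulfonylhydrazone) of 4 (C9 ketone free, C8 epimers) | CC1CC(=NNS(=O)(=O)c2ccc(C)cc2)[C@@H]3C(C)(C)CCC[C@]3(C)C1=O | intermediate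
6 | C6 N-(1,3,2-benzodioxaborol-2-yl)-N'-tosylhydrazine from 5 (C6 and C8 epimers) | CC1CC(N(B2Oc3ccccc3O2)NS(=O)(=O)c4ccc(C)cc4)[C@@H]5C(C)(C)CCC[C@]5(C)C1=O | intermediate (not isolated)
7 | (4aR,8aS)-2,5,5,8a-tetramethyloctahydronaphthalen-1(2H)-one, epimer mixture at drimane C8 | CC1CC[C@@H]2C(C)(C)CCC[C@]2(C)C1=O | intermediate (not isolated)
8 | (2S,4aR,8aS)-2,5,5,8a-tetramethyloctahydronaphthalen-1(2H)-one (cis-fused; C8 methyl cis to C10 methyl) | C[C@H]1CC[C@@H]2C(C)(C)CCC[C@]2(C)C1=O | intermediate
9 | (2S,4aR,8aS)-2,5,5,8a-tetramethyl-1-methylidenedecahydronaphthalene | C[C@H]1CC[C@@H]2C(C)(C)CCC[C@]2(C)C1=C | intermediate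
10 | C11 monoalkylborane from 9 (C9 hydrogen cis to the C8 and C10 methyls) | C[C@H]1CC[C@@H]2C(C)(C)CCC[C@]2(C)[C@@H]1CB | intermediate (not isolated)
11 | [(1R,2S,4aR,8aS)-2,5,5,8a-tetramethyldecahydronaphthalen-1-yl]methanol | C[C@H]1CC[C@@H]2C(C)(C)CCC[C@]2(C)[C@@H]1CO | intermediate
12 | (1R,2S,4aR,8aS)-2,5,5,8a-tetramethyldecahydronaphthalene-1-carbaldehyde | C[C@H]1CC[C@@H]2C(C)(C)CCC[C@]2(C)[C@@H]1C=O | intermediate
13 | 2,4,5-trihydroxybenzaldehyde | O=Cc1cc(O)c(O)cc1O | starting material
14 | 2,4,5-tris(methoxymethoxy)benzaldehyde | O=Cc1cc(OCOC)c(OCOC)cc1OCOC | intermediate
15 | lithium (4-methylpiperazin-1-yl)[2,4,5-tris(methoxymethoxy)phenyl]methanolate | [Li]OC(N1CCN(C)CC1)c1cc(OCOC)c(OCOC)cc1OCOC | intermediate (not isolated)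
16 | 3-lithio derivative of 15 (lithium between the C2 and C4 acetal oxygens) | [Li]OC(N1CCN(C)CC1)c1cc(OCOC)c(OCOC)c([Li])c1OCOC | intermediate (not isolated)
17 | 3-{hydroxy[(1R,2S,4aR,8aS)-2,5,5,8a-tetramethyldecahydronaphthalen-1-yl]methyl}-2,4,5-tris(methoxymethoxy)benzaldehyde, C11 epimers | C[C@H]1CC[C@@H]2C(C)(C)CCC[C@]2(C)[C@@H]1C(O)c1c(OCOC)c(OCOC)cc(C=O)c1OCOC | intermediate
18 | 3-{(E)-[(2S,4aR,8aS)-2,5,5,8a-tetramethyloctahydronaphthalen-1(2H)-ylidene]methyl}-2,4,5-tris(methoxymethoxy)benzaldehyde | C[C@H]1CC[C@@H]2C(C)(C)CCC[C@]2(C)/C1=C/c1c(OCOC)c(OCOC)cc(C=O)c1OCOC | intermediate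
19 | tris(trimethylsilyl) ether of 20 | C[C@H]1CC[C@@H]2C(C)(C)CCC[C@]2(C)/C1=C/c1c(O[Si](C)(C)C)c(O[Si](C)(C)C)cc(C=O)c1O[Si](C)(C)C | intermediate (not isolated)
20 | 2,4,5-trihydroxy-3-{(E)-[(2S,4aR,8aS)-2,5,5,8a-tetramethyloctahydronaphthalen-1(2H)-ylidene]methyl}benzaldehyde (CNP0111013.2) | C[C@H]1CC[C@@H]2C(C)(C)CCC[C@]2(C)/C1=C/c1c(O)c(O)cc(C=O)c1O | target

## Step count and least certain steps

Total step count: 11. Longest linear sequence: 10 (steps 1 to 7 and 9 to 11, from 1 and 2 to 20); step 8 is a one-step branch.

**Step 1 (key step).** The most likely failure is low conversion: the cis methyl group of 2 disfavours the s-cis conformer, so Lewis-acid-induced oligomerisation of the diene or a stepwise capture of the zwitterion can outrun the cycloaddition. A second failure is weak discrimination between the two enantiotopic alkene faces by a catalyst bound at only one point. The fallback sets out from 1 and comes back at 7. Mesityl oxide F1 would be converted with LiN(i-Pr)2 and TBSCl into 2-(tert-butyldimethylsilyloxy)-4-methylpenta-1,3-diene F2, which keeps the carbon skeleton of 2 but has a far more nucleophilic CH2 terminus. With 1 under the same titanium catalyst it could form the C1–C10 bond by Mukaiyama–Michael addition and then close the C4–C5 bond by intramolecular Michael addition of the titanium enolate, a stepwise course that does not need the s-cis diene, to give the C2 silyl enol ether F3. Dilute acid would give the 2,6,9-trione F4 and hydrogenation the saturated trione F5. Two equivalents of TsNHNH2 would give the C2,C6-bis(tosylhydrazone) F6 (C9 again too hindered), and catecholborane followed by NaOAc·3H2O would give 7, which is equilibrated to 8 as in step 4.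

**Step 4.** The equilibrium at C8 may be less one-sided than the conformational argument suggests, which would leave a mixture of C8 epimers that is hard to separate. The fallback sets out from 3 and comes back at 8, fixing C8 kinetically. Condensation of 3 with TsNHNH2 at C6 would give the conjugated tosylhydrazone F7. Catecholborane should deliver hydride to C6 on the face opposite ring A, and the allylic diazene released by NaOAc·3H2O should pass its hydrogen suprafacially to C8 on the ring A face. That places the C8 methyl cis to the C10 methyl and moves the alkene to C6=C7, giving the dienone F8. Hydrogenation (H2, Pd/C) would then give 8, and step 5 would be run with the non-basic Cp2TiMe2 so that C8 is not re-equilibrated.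

**Step 3.** Enolisation at C5 during the condensation could erode the cis ring fusion, or the condensation at C6 could be sluggish next to the C4 gem-dimethyl group and start to involve C9. The fallback sets out from 4 and comes back at 7. NaBH4 in MeOH at −40 °C should reduce only the C6 carbonyl to the hydroxy ketone F9. 1,1'-Thiocarbonyldiimidazole would give the imidazole-1-carbothioate F10, and Bu3SnH with AIBN in hot toluene (Barton–McCombie deoxygenation) would give 7 without acid or base at the stage where C5 is enolisable.

**Step 9.** Competing lithiation at C6, which is ortho to both the amino alkoxide and the C5 acetal oxygen, would give a regioisomeric adduct; the basic aryllithium could also enolise 12 instead of adding. The fallback sets out from 14 and comes back at 16. NBS in MeCN should brominate the position between the two acetal oxygens to give 3-bromo-2,4,5-tris(methoxymethoxy)benzaldehyde F11. Lithium N-methylpiperazide would give its α-amino alkoxide F12, and bromine–lithium exchange with n-BuLi at −78 °C would give 16 with the site fixed by the halogen and with no excess base present when 12 is added.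

**Step 10.** If the elimination runs as a stereospecific syn process from each C11 epimer and not through the ion pair, a mixture of alkene geometries would result; sulfamate formation at the crowded carbinol may also be slow. The fallback sets out from 18 as a mixture of alkene isomers and comes back at 18. Reversible thiyl-radical addition (PhSSPh, hν, benzene) would equilibrate the alkene and should funnel the Z isomer to the E isomer, since only E keeps the aryl ring clear of C10. No new compound is made.

## Further compounds

F1 | step 1 | mesityl oxide (purchased) | CC(=O)C=C(C)C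
F2 | step 1 | 2-(tert-butyldimethylsilyloxy)-4-methylpenta-1,3-diene | C=C(O[Si](C)(C)C(C)(C)C)C=C(C)C
F3 | step 1 | C2 tert-butyldimethylsilyl enol ether analogue of 3 | CC1=CC(=O)[C@@H]2C(C)(C)C=C(O[Si](C)(C)C(C)(C)C)C[C@]2(C)C1=O
F4 | step 1 | cis-fused 4,4,8,10-tetramethyl-Δ7-octalin-2,6,9-trione | CC1=CC(=O)[C@@H]2C(C)(C)CC(=O)C[C@]2(C)C1=O
F5 | step 1 | cis-fused 4,4,8,10-tetramethyldecalin-2,6,9-trione (C8 epimers) | CC1CC(=O)[C@@H]2C(C)(C)CC(=O)C[C@]2(C)C1=O
F6 | step 1 | C2,C6-bis(p-toluenesulfonylhydrazone) of F5 | CC1CC(=NNS(=O)(=O)c2ccc(C)cc2)[C@@H]3C(C)(C)CC(=NNS(=O)(=O)c4ccc(C)cc4)C[C@]3(C)C1=O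
F7 | step 4 | C6 p-toluenesulfonylhydrazone of 3 | CC1=CC(=NNS(=O)(=O)c2ccc(C)cc2)[C@@H]3C(C)(C)C=CC[C@]3(C)C1=O
F8 | step 4 | (8S)-cis-fused 4,4,8,10-tetramethyl-2,6-diene-9-one (C2=C3 and C6=C7 alkenes) | C[C@H]1C=C[C@@H]2C(C)(C)C=CC[C@]2(C)C1=O
F9 | step 3 | C6 hydroxy C9 ketone from 4 (C6 and C8 epimers) | CC1CC(O)[C@@H]2C(C)(C)CCC[C@]2(C)C1=O
F10 | step 3 | O-(imidazole-1-carbothioyl) derivative of F9 | CC1CC(OC(=S)n2ccnc2)[C@@H]3C(C)(C)CCC[C@]3(C)C1=O
F11 | step 9 | 3-bromo-2,4,5-tris(methoxymethoxy)benzaldehyde | O=Cc1cc(OCOC)c(OCOC)c(Br)c1OCOC
F12 | step 9 | lithium (4-methylpiperazin-1-yl)[3-bromo-2,4,5-tris(methoxymethoxy)phenyl]methanolate | [Li]OC(N1CCN(C)CC1)c1cc(OCOC)c(OCOC)c(Br)c1OCOC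
F0 | step 10 | none | none
A1 | alternative 1 | (S)-4-benzyl-3-[(2E,8Z,10E)-3,7,7-trimethyldodeca-2,8,10-trienoyl]oxazolidin-2-one | C/C=C/C=C\C(C)(C)CCC/C(C)=C/C(=O)N1C(=O)OC[C@@H]1Cc1ccccc1
A2 | alternative 1 | cis-fused Δ6-octalin with the C9 acyl oxazolidinone | C[C@H]1C=C[C@@H]2C(C)(C)CCC[C@]2(C)[C@H]1C(=O)N1C(=O)OC[C@@H]1Cc1ccccc1
A3 | alternative 2 | 1,3,3,5-tetramethyl-2-vinylbicyclo[2.2.2]oct-5-en-2-ol (vinyl syn to the alkene bridge) | C=C[C@]1(O)C(C)(C)[C@H]2CC[C@]1(C)C=C2C
A4 | alternative 2 | cis-fused 4,4,8,10-tetramethyl-Δ8-octal-3-one | CC1=C[C@@]2(C)CCC(=O)C(C)(C)[C@H]2CC1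
A5 | alternative 3 | 3-[(3S)-3-methyl-5-[(1R)-2,6,6-trimethylcyclohex-2-en-1-yl]pent-1-yn-1-yl]-2,4,5-tris(methoxymethoxy)benzaldehyde | CC1=CCCC(C)(C)[C@H]1CC[C@H](C)C#Cc1c(OCOC)c(OCOC)cc(C=O)c1OCOC
A6 | alternative 3 | 1,2-dehydro analogue of 18 | C[C@H]1CC[C@@H]2C(C)(C)CC=C[C@]2(C)/C1=C/c1c(OCOC)c(OCOC)cc(C=O)c1OCOC
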